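Everything rests on cutting ring B out of the macrocycle. That para-phenylene carries only the diaryl ether oxygen and, para to it, the CH2 on piperazine C2, with four CH positions between: the pattern left when a terminal alkyne adds across C3 and C6 of a 5-aryloxy-2-pyrone and CO2 departs. One thermal operation thus forms two C–C bonds, ring B and the 14-membered cyclophane, the ether oxygen arriving already attached to ring A. The precursor is a cis-(2S,5S)-piperazine, both nitrogens trifluoroacetylated, with a propargyl arm on C2 and on C5 a 4-methoxybenzyl arm whose C3 oxygen carries the pyrone. Guanine is annulated last onto the ortho-formylated ring A phenol.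

Key step: step 11

Remarks on the chemistry (assumptions):
- Starting materials 1 and 6 are the catalogue N-Boc derivatives of 3-iodo-L-tyrosine and L-propargylglycine; 24 is used as its commercial sulfate.
- Ring A numbering: C1 carries the benzylic CH2, C3 the ether oxygen, C4 the methoxy or hydroxyl group, C5 the position that later bears the formyl group and the guanine. Both piperazine centres are S (cis, from two L-amino acids) in every numbered compound.
- A ten-atom tether is too long to impose the mode of addition, so para selectivity is entrusted to an unsubstituted alkyne terminus. The terminus is therefore free in the key step and is masked as its C-trimethylsilyl derivative only for step 9, where a free terminal alkyne would give metal acetylides.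
- The trifluoroacetamides are kept through the thermal step and the BBr3 step and are exchanged for Boc only before the base-mediated formylation.
- Either face of the pyrone may be used in step 11; both bridgehead configurations of 18 collapse to 19, so its SMILES leaves the bridgeheads undefined.

Step 1
Reactants: 1 N-Boc-3-iodo-L-tyrosine
Product: 2 methyl N-Boc-3-iodo-O-methyl-L-tyrosinate
Conditions: MeI (3 equiv), K2CO3 (3 equiv), DMF, rt
Reagents that add atoms: iodomethane, CI
Why: Williamson O-methylation of the phenoxide and alkylation of the carboxylate occur together under carbonate, which leaves the carbamate N–H and the α-stereocentre untouched.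

Step 2
Reactants: 2 methyl N-Boc-3-iodo-O-methyl-L-tyrosinate
Product: 4 methyl N-Boc-3-hydroxy-4-methoxy-L-phenylalaninate, via pinacol boronate 3 (not isolated)
Conditions: B2pin2, PdCl2(dppf) (5 mol%), KOAc, dioxane, 85 °C; then 30% H2O2, THF/H2O, 0 °C to rt
Reagents that add atoms: bis(pinacolato)diboron, CC1(C)OB(OC1(C)C)B1OC(C)(C)C(C)(C)O1 (boryl group of 3 only); hydrogen peroxide, OO (hydroxyl oxygen of 4)
Why: Miyaura borylation of the aryl iodide followed by oxidation of the C–B bond places the hydroxyl at the former iodine position without touching ester, carbamate or stereocentre.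

Step 3
Reactants: 4 methyl N-Boc-3-hydroxy-4-methoxy-L-phenylalaninate
Product: 5 methyl 3-hydroxy-4-methoxy-L-phenylalaninate hydrochloride
Conditions: 4 M HCl in dioxane, rt
Reagents that add atoms: hydrogen chloride, Cl
Why: Acidolysis of the tert-butyl carbamate (loss of 2-methylpropene and CO2) gives the ammonium salt, while the methyl ester, aryl ether and phenol are inert to anhydrous HCl.

Step 4
Reactants: 5 methyl 3-hydroxy-4-methoxy-L-phenylalaninate hydrochloride; 6 N-Boc-L-propargylglycine
Product: 7 methyl N-(N-Boc-L-propargylglycyl)-3-hydroxy-4-methoxy-L-phenylalaninate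
Conditions: EDC·HCl, HOBt, N-methylmorpholine, CH2Cl2/DMF, 0 °C to rt
Reagents that add atoms: none
Why: Carbodiimide/HOBt amide coupling of a urethane-protected acid resists oxazolone racemisation, and the amine is far more nucleophilic than the phenol.

Step 5
Reactants: 7 methyl N-(N-Boc-L-propargylglycyl)-3-hydroxy-4-methoxy-L-phenylalaninate
Product: 9 (3S,6S)-3-(3-hydroxy-4-methoxybenzyl)-6-(prop-2-yn-1-yl)piperazine-2,5-dione, via dipeptide amino ester 8 (not isolated)
Conditions: TFA/CH2Cl2 (1:2), rt; evaporate; then N-methylmorpholine, AcOH, 2-butanol/toluene (4:1), reflux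
Reagents that add atoms: none
Why: Boc acidolysis then intramolecular aminolysis of the methyl ester (diketopiperazine formation) in a weakly acidic buffer keeps both L-centres, so the cis-(3S,6S) ring should result.

Step 6
Reactants: 9 (3S,6S)-3-(3-hydroxy-4-methoxybenzyl)-6-(prop-2-yn-1-yl)piperazine-2,5-dione
Product: 10 (2S,5S)-2-(3-hydroxy-4-methoxybenzyl)-5-(prop-2-yn-1-yl)piperazine
Conditions: LiAlH4 (8 equiv), THF, reflux; Rochelle-salt work-up
Reagents that add atoms: none
Why: Amide reduction with LiAlH4 converts both lactams to amines without involving the stereocentres, and an isolated homopropargylic alkyne is not hydroaluminated in THF at reflux (borane is avoided because it would hydroborate the alkyne).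

Step 7
Reactants: 10 (2S,5S)-2-(3-hydroxy-4-methoxybenzyl)-5-(prop-2-yn-1-yl)piperazine
Product: 12 (2S,5S)-2-(3-hydroxy-4-methoxybenzyl)-5-(prop-2-yn-1-yl)-1,4-bis(trifluoroacetyl)piperazine, via tris(trifluoroacetyl) compound 11 (not isolated)
Conditions: (CF3CO)2O (4 equiv), pyridine, CH2Cl2, 0 °C to rt; then MeOH, rt
Reagents that add atoms: trifluoroacetic anhydride, O=C(OC(=O)C(F)(F)F)C(F)(F)F
Why: N-acylation by the anhydride is exhaustive, and the aryl trifluoroacetate that forms alongside is an active ester that methanol cleaves selectively while the tertiary trifluoroacetamides stay.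

Step 8
Reactants: 12 (2S,5S)-2-(3-hydroxy-4-methoxybenzyl)-5-(prop-2-yn-1-yl)-1,4-bis(trifluoroacetyl)piperazine
Product: 14 (2S,5S)-2-(3-hydroxy-4-methoxybenzyl)-5-[3-(trimethylsilyl)prop-2-yn-1-yl]-1,4-bis(trifluoroacetyl)piperazine, via O,C-bis(trimethylsilyl) compound 13 (not isolated)
Conditions: Me3SiOTf (2.5 equiv), Et3N (3 equiv), Zn(OTf)2 (20 mol%), CH2Cl2, rt; then MeOH, aq citric acid, rt
Reagents that add atoms: trimethylsilyl trifluoromethanesulfonate, C[Si](C)(C)OS(=O)(=O)C(F)(F)F
Why: Zinc-catalysed C-silylation of a terminal alkyne (zinc acetylide trapped by the silyl triflate) masks the acidic C–H under conditions that spare the trifluoroacetamides, and the labile aryl silyl ether is removed again by mildly acidic methanolysis while the C–Si bond holds.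

Step 9
Reactants: 14 (2S,5S)-2-(3-hydroxy-4-methoxybenzyl)-5-[3-(trimethylsilyl)prop-2-yn-1-yl]-1,4-bis(trifluoroacetyl)piperazine; 15 5-bromo-2H-pyran-2-one
Product: 16 (2S,5S)-2-[4-methoxy-3-(2-oxo-2H-pyran-5-yloxy)benzyl]-5-[3-(trimethylsilyl)prop-2-yn-1-yl]-1,4-bis(trifluoroacetyl)piperazine
Conditions: Pd(OAc)2 (5 mol%), tBuXPhos (10 mol%), K3PO4 (2 equiv), toluene, 80 °C
Reagents that add atoms: none
Why: Palladium-catalysed C–O cross-coupling of a phenol with a C(sp2) bromide (Buchwald–Hartwig-type etherification with a bulky biarylphosphine) should work because the electron-poor pyronyl bromide adds readily to zerovalent palladium and undergoes easy C–O reductive elimination, while the sparingly soluble phosphate keeps free phenoxide low enough to spare the lactone.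

Step 10
Reactants: 16 (2S,5S)-2-[4-methoxy-3-(2-oxo-2H-pyran-5-yloxy)benzyl]-5-[3-(trimethylsilyl)prop-2-yn-1-yl]-1,4-bis(trifluoroacetyl)piperazine
Product: 17 (2S,5S)-2-[4-methoxy-3-(2-oxo-2H-pyran-5-yloxy)benzyl]-5-(prop-2-yn-1-yl)-1,4-bis(trifluoroacetyl)piperazine
Conditions: AgNO3 (20 mol%), acetone/H2O, rt, dark
Reagents that add atoms: none
Why: Silver-catalysed protodesilylation of the alkynylsilane (silver acetylide protonated by water) runs at neutral pH, so the base-sensitive pyrone and trifluoroacetamides should survive.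

Step 11
Reactants: 17 (2S,5S)-2-[4-methoxy-3-(2-oxo-2H-pyran-5-yloxy)benzyl]-5-(prop-2-yn-1-yl)-1,4-bis(trifluoroacetyl)piperazine
Product: 19 N,N'-bis(trifluoroacetyl)-O-methylpiperazinomycin, via bridged lactone cycloadduct 18 (not isolated)
Conditions: 1,2-dichlorobenzene (2 mM, degassed), BHT (10 mol%), 200 °C, sealed vessel
Reagents that add atoms: none
Why: Thermal [4+2] cycloaddition of the terminal alkyne across C3 and C6 of the 2-pyrone gives the 2-oxabicyclo[2.2.2]octadienone 18, which loses CO2 by retro-[4+2] to leave the benzene ring. The closest known reaction type is the intramolecular 2-pyrone–alkyne Diels–Alder/decarboxylation used to build the bent para-phenylene of aza-paracyclophanes. Ring B closes by the cycloaddition itself (bonds C3–internal alkyne carbon and C6–terminal alkyne carbon), and the 14-membered ring closes in the same event as a type 2 intramolecular cycloaddition whose ten-atom tether runs from pyrone C5 through the ether oxygen, ring A, the piperazine and the propargylic CH2 to the internal alkyne carbon. No stereocentre is created: C2 and C5 of the piperazine meet neither acid nor base and keep their configuration, and the bridgehead centres of 18 vanish on aromatisation. The step needs the para mode of addition (internal alkyne carbon to C3, not to C6) and ring closure in preference to oligomerisation; the unsubstituted alkyne terminus pairs with C6, the more electrophilic and more hindered diene end flanked by the ring oxygen and the aryloxy-bearing C5, leaving the substituted carbon for the open C3, while high dilution and the two N-acyl groups, which hold both cis arms pseudoaxial on one face and remove amine nucleophilicity toward the pyrone, favour the intramolecular path. Loss of CO2 and aromatisation make the sequence irreversible and pay for the strain of the cyclophane.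

Step 12
Reactants: 19 N,N'-bis(trifluoroacetyl)-O-methylpiperazinomycin
Product: 20 N,N'-bis(trifluoroacetyl)piperazinomycin
Conditions: BBr3 (4 equiv), CH2Cl2, −78 to 0 °C; MeOH then H2O quench
Reagents that add atoms: none
Why: Lewis-acid cleavage of the aryl methyl ether by BBr3 proceeds by bromide attack on the methyl group, a path closed to the diaryl ether, and trifluoroacetamides are inert to the reagent.

Step 13
Reactants: 20 N,N'-bis(trifluoroacetyl)piperazinomycin
Product: 22 N,N'-bis(tert-butoxycarbonyl)piperazinomycin, via piperazinomycin 21 (not isolated)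
Conditions: K2CO3 (6 equiv), MeOH/H2O (4:1), 40 °C; then Boc2O (2.5 equiv), rt
Reagents that add atoms: di-tert-butyl dicarbonate, CC(C)(C)OC(=O)OC(=O)OC(C)(C)C
Why: Carbonate-mediated solvolysis of the two trifluoroacetamides followed by N-acylation of the freed secondary amines with Boc2O should give the bis-carbamate, any aryl tert-butyl carbonate being cleaved again in the methanolic carbonate so that the phenol ends free.

Step 14
Reactants: 22 N,N'-bis(tert-butoxycarbonyl)piperazinomycin
Product: 23 5-formyl-N,N'-bis(tert-butoxycarbonyl)piperazinomycin (formyl on ring A C5, ortho to the hydroxyl)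
Conditions: MgCl2 (3 equiv), Et3N (6 equiv), (CH2O)n (10 equiv), MeCN, reflux; cold aq citric acid work-up
Reagents that add atoms: paraformaldehyde (as formaldehyde), C=O
Why: Magnesium-mediated ortho-formylation of a phenol (Casnati–Skattebøl reaction) delivers formaldehyde through the magnesium phenoxide to the only free ortho position, ring A C5, and leaves the non-phenolic ring B and the carbamates untouched.

Step 15
Reactants: 23 5-formyl-N,N'-bis(tert-butoxycarbonyl)piperazinomycin; 24 2,5,6-triaminopyrimidin-4(3H)-one sulfate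
Product: 26 N,N'-bis(tert-butoxycarbonyl)guanipiperazine A, via Schiff base 25 (not isolated)
Conditions: NaOAc (2.5 equiv), DMSO, 60 °C; then O2 (1 atm), 100 °C
Reagents that add atoms: none
Why: Traube-type oxidative cyclocondensation, in which the most nucleophilic 5-amino group forms the Schiff base, the 6-amino group adds to it and oxygen dehydrogenates the dihydropurine, should give the 8-arylguanine under neutral conditions that the carbamates and the fully ortho/para-substituted phenol tolerate.

Step 16
Reactants: 26 N,N'-bis(tert-butoxycarbonyl)guanipiperazine A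
Product: 27 guanipiperazine A
Conditions: TFA/CH2Cl2 (1:1), rt; then aq NH3 to the free base
Reagents that add atoms: none
Why: Acidolysis of both tert-butyl carbamates is clean because guanine, phenol and diaryl ether are stable to trifluoroacetic acid and the stereocentres next to protonated amines cannot epimerise.

Compound list
1 | N-Boc-3-iodo-L-tyrosine | CC(C)(C)OC(=O)N[C@@H](Cc1ccc(O)c(I)c1)C(=O)O | starting material
2 | methyl N-Boc-3-iodo-O-methyl-L-tyrosinate | COC(=O)[C@H](Cc1ccc(OC)c(I)c1)NC(=O)OC(C)(C)C | intermediate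
3 | methyl N-Boc-4-methoxy-3-(pinacolboryl)-L-phenylalaninate | COC(=O)[C@H](Cc1ccc(OC)c(B2OC(C)(C)C(C)(C)O2)c1)NC(=O)OC(C)(C)C | intermediate (not isolated)
4 | methyl N-Boc-3-hydroxy-4-methoxy-L-phenylalaninate | COC(=O)[C@H](Cc1ccc(OC)c(O)c1)NC(=O)OC(C)(C)C | intermediate
5 | methyl 3-hydroxy-4-methoxy-L-phenylalaninate hydrochloride | COC(=O)[C@H](Cc1ccc(OC)c(O)c1)N.Cl | intermediate
6 | N-Boc-L-propargylglycine, (S)-2-(Boc-amino)pent-4-ynoic acid | C#CC[C@@H](C(=O)O)NC(=O)OC(C)(C)C | starting material
7 | methyl N-(N-Boc-L-propargylglycyl)-3-hydroxy-4-methoxy-L-phenylalaninate | C#CC[C@H](NC(=O)OC(C)(C)C)C(=O)N[C@@H](Cc1ccc(OC)c(O)c1)C(=O)OC | intermediate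
8 | methyl N-(L-propargylglycyl)-3-hydroxy-4-methoxy-L-phenylalaninate | C#CC[C@H](N)C(=O)N[C@@H](Cc1ccc(OC)c(O)c1)C(=O)OC | intermediate (not isolated)
9 | (3S,6S)-3-(3-hydroxy-4-methoxybenzyl)-6-(prop-2-yn-1-yl)piperazine-2,5-dione | C#CC[C@@H]1NC(=O)[C@H](Cc2ccc(OC)c(O)c2)NC1=O | intermediate
10 | (2S,5S)-2-(3-hydroxy-4-methoxybenzyl)-5-(prop-2-yn-1-yl)piperazine | C#CC[C@H]1CN[C@H](CN1)Cc1ccc(OC)c(O)c1 | intermediate
11 | (2S,5S)-2-[4-methoxy-3-(trifluoroacetoxy)benzyl]-5-(prop-2-yn-1-yl)-1,4-bis(trifluoroacetyl)piperazine | C#CC[C@H]1CN(C(=O)C(F)(F)F)[C@H](CN1C(=O)C(F)(F)F)Cc1ccc(OC)c(OC(=O)C(F)(F)F)c1 | intermediate (not isolated)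
12 | (2S,5S)-2-(3-hydroxy-4-methoxybenzyl)-5-(prop-2-yn-1-yl)-1,4-bis(trifluoroacetyl)piperazine | C#CC[C@H]1CN(C(=O)C(F)(F)F)[C@H](CN1C(=O)C(F)(F)F)Cc1ccc(OC)c(O)c1 | intermediate
13 | (2S,5S)-2-[4-methoxy-3-(trimethylsilyloxy)benzyl]-5-[3-(trimethylsilyl)prop-2-yn-1-yl]-1,4-bis(trifluoroacetyl)piperazine | C[Si](C)(C)C#CC[C@H]1CN(C(=O)C(F)(F)F)[C@H](CN1C(=O)C(F)(F)F)Cc1ccc(OC)c(O[Si](C)(C)C)c1 | intermediate (not isolated)
14 | (2S,5S)-2-(3-hydroxy-4-methoxybenzyl)-5-[3-(trimethylsilyl)prop-2-yn-1-yl]-1,4-bis(trifluoroacetyl)piperazine | C[Si](C)(C)C#CC[C@H]1CN(C(=O)C(F)(F)F)[C@H](CN1C(=O)C(F)(F)F)Cc1ccc(OC)c(O)c1 | intermediate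
15 | 5-bromo-2H-pyran-2-one | O=c1ccc(Br)co1 | starting material
16 | (2S,5S)-2-[4-methoxy-3-(2-oxo-2H-pyran-5-yloxy)benzyl]-5-[3-(trimethylsilyl)prop-2-yn-1-yl]-1,4-bis(trifluoroacetyl)piperazine | C[Si](C)(C)C#CC[C@H]1CN(C(=O)C(F)(F)F)[C@H](CN1C(=O)C(F)(F)F)Cc1ccc(OC)c(Oc2ccc(=O)oc2)c1 | intermediate
17 | (2S,5S)-2-[4-methoxy-3-(2-oxo-2H-pyran-5-yloxy)benzyl]-5-(prop-2-yn-1-yl)-1,4-bis(trifluoroacetyl)piperazine (key-step precursor) | C#CC[C@H]1CN(C(=O)C(F)(F)F)[C@H](CN1C(=O)C(F)(F)F)Cc1ccc(OC)c(Oc2ccc(=O)oc2)c1 | intermediate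
18 | macrocyclic 2-oxabicyclo[2.2.2]octa-5,7-dien-3-one cycloadduct (alkyne carbons bonded to pyrone C3 and C6, bridgeheads undefined) | O=C1OC2C=C3C1C=C2Oc4cc(ccc4OC)C[C@H]5CN(C(=O)C(F)(F)F)[C@@H](C3)CN5C(=O)C(F)(F)F | intermediate (not isolated)
19 | N,N'-bis(trifluoroacetyl)-O-methylpiperazinomycin (14-membered cyclophane: ring A with C4 methoxy, para-phenylene ring B, (2S,5S)-piperazine) | COc1ccc2cc1Oc1ccc(cc1)C[C@H]1CN(C(=O)C(F)(F)F)[C@H](CN1C(=O)C(F)(F)F)C2 | intermediate
20 | N,N'-bis(trifluoroacetyl)piperazinomycin | Oc1ccc2cc1Oc1ccc(cc1)C[C@H]1CN(C(=O)C(F)(F)F)[C@H](CN1C(=O)C(F)(F)F)C2 | intermediate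
21 | piperazinomycin | Oc1ccc2cc1Oc1ccc(cc1)C[C@H]1CN[C@H](CN1)C2 | intermediate (not isolated)
22 | N,N'-bis(tert-butoxycarbonyl)piperazinomycin | Oc1ccc2cc1Oc1ccc(cc1)C[C@H]1CN(C(=O)OC(C)(C)C)[C@H](CN1C(=O)OC(C)(C)C)C2 | intermediate
23 | 5-formyl-N,N'-bis(tert-butoxycarbonyl)piperazinomycin (CHO on ring A C5) | O=Cc1cc2cc(c1O)Oc1ccc(cc1)C[C@H]1CN(C(=O)OC(C)(C)C)[C@H](CN1C(=O)OC(C)(C)C)C2 | intermediate
24 | 2,5,6-triaminopyrimidin-4(3H)-one sulfate | Nc1nc(N)c(N)c(=O)[nH]1.OS(=O)(=O)O | starting material
25 | (E)-Schiff base of aldehyde 23 with the 5-amino group of 2,5,6-triaminopyrimidin-4(3H)-one | Nc1nc(N)c(/N=C/c2cc3cc(c2O)Oc2ccc(cc2)C[C@H]2CN(C(=O)OC(C)(C)C)[C@H](CN2C(=O)OC(C)(C)C)C3)c(=O)[nH]1 | intermediate (not isolated)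
26 | N,N'-bis(tert-butoxycarbonyl)guanipiperazine A (guanin-8-yl on ring A C5) | Nc1nc2nc(-c3cc4cc(c3O)Oc3ccc(cc3)C[C@H]3CN(C(=O)OC(C)(C)C)[C@H](CN3C(=O)OC(C)(C)C)C4)[nH]c2c(=O)[nH]1 | intermediate
27 | guanipiperazine A | Nc1nc2nc(-c3cc4cc(c3O)Oc3ccc(cc3)C[C@H]3CN[C@H](CN3)C4)[nH]c2c(=O)[nH]1 | target

Total step count: 16. Longest linear sequence: 16 steps (1 to 27; compounds 6, 15 and 24 are bought).

Steps most likely to fail

1. Step 11. The cycloaddition may take the meta course (internal alkyne carbon bonding to C6), may be outrun by intermolecular cycloaddition at the temperature the long tether requires, or the pyrone may decompose before the chain folds. The fallback closes the macrocycle by the known Ullmann diaryl ether cyclisation; it sets out from 5 and comes back at 21. Carbodiimide coupling of 5 with commercial N-Boc-4-iodo-L-phenylalanine should give methyl N-(N-Boc-4-iodo-L-phenylalanyl)-3-hydroxy-4-methoxy-L-phenylalaninate F1. Boc removal and cyclisation as in step 5 would give the iodobenzyl diketopiperazine F2. BH3·THF at reflux, usable here because no alkyne is present and borane spares the aryl iodide, would give the iodobenzyl piperazine F3. Boc2O followed by brief K2CO3/MeOH would give the bis-carbamate phenol F4. Intramolecular Ullmann etherification (CuI, N,N-dimethylglycine, Cs2CO3, dioxane, 100 °C, 2 mM) would close the 14-membered ring at the aryl C–O bond to give N,N'-bis(tert-butoxycarbonyl)-O-methylpiperazinomycin F5. BBr3 would then remove the methyl ether and both carbamates to give piperazinomycin 21, which is treated with Boc2O as in the second stage of step 13 to reach 22.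

2. Step 9. Phenoxide may add to C6 of the pyrone and open the lactone, the C–Si bond may be cleaved by phenoxide so that the freed alkyne is alkynylated, or C–O reductive elimination may lag behind catalyst decay. The fallback reverses the polarity of the coupling; it sets out from 14 and 15 and comes back at 16. Miyaura borylation of 15 (B2pin2, PdCl2(dppf), KOAc, dioxane, 80 °C) should give the pyronyl pinacol boronate F6. Chan–Lam–Evans coupling of F6 with phenol 14 (Cu(OAc)2, pyridine, 4 Å sieves, CH2Cl2, air, rt) would then form the same ether at room temperature without inorganic base; the silylated alkyne cannot enter oxidative acetylide coupling under divalent copper.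

3. Step 15. The intramolecularly hydrogen-bonded Schiff base may resist attack by the weakly nucleophilic 6-amino group, the oxidant may engage the electron-rich phenol, or the carbamates may be lost on prolonged heating. The fallback is the non-oxidative Traube sequence; it sets out from 23 and comes back at 26. Pinnick oxidation (NaClO2, NaH2PO4, 2-methyl-2-butene, tBuOH/H2O) should give the salicylic acid F7. Carbodiimide coupling of F7 with the 5-amino group of 24 (freed with NaOAc) would give the 5-carboxamide F8. Cyclodehydration (aq NaOH/dioxane at reflux, or hexamethyldisilazane with (NH4)2SO4) would close the imidazole ring to 26 without any oxidant, conditions the carbamates withstand.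

Further compounds
F1 | step 11 | methyl N-(N-Boc-4-iodo-L-phenylalanyl)-3-hydroxy-4-methoxy-L-phenylalaninate | CC(C)(C)OC(=O)N[C@@H](Cc1ccc(I)cc1)C(=O)N[C@@H](Cc1ccc(OC)c(O)c1)C(=O)OC
F2 | step 11 | (3S,6S)-3-(3-hydroxy-4-methoxybenzyl)-6-(4-iodobenzyl)piperazine-2,5-dione | Ic1ccc(cc1)C[C@@H]1NC(=O)[C@H](Cc2ccc(OC)c(O)c2)NC1=O
F3 | step 11 | (2S,5S)-2-(3-hydroxy-4-methoxybenzyl)-5-(4-iodobenzyl)piperazine | Ic1ccc(cc1)C[C@H]1CN[C@H](CN1)Cc1ccc(OC)c(O)c1
F4 | step 11 | di-tert-butyl (2S,5S)-2-(3-hydroxy-4-methoxybenzyl)-5-(4-iodobenzyl)piperazine-1,4-dicarboxylate | Ic1ccc(cc1)C[C@H]1CN(C(=O)OC(C)(C)C)[C@H](CN1C(=O)OC(C)(C)C)Cc1ccc(OC)c(O)c1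
F5 | step 11 | N,N'-bis(tert-butoxycarbonyl)-O-methylpiperazinomycin | COc1ccc2cc1Oc1ccc(cc1)C[C@H]1CN(C(=O)OC(C)(C)C)[C@H](CN1C(=O)OC(C)(C)C)C2
F6 | step 9 | 5-(4,4,5,5-tetramethyl-1,3,2-dioxaborolan-2-yl)-2H-pyran-2-one | O=c1ccc(B2OC(C)(C)C(C)(C)O2)co1
F7 | step 15 | 5-carboxy-N,N'-bis(tert-butoxycarbonyl)piperazinomycin (CO2H on ring A C5) | OC(=O)c1cc2cc(c1O)Oc1ccc(cc1)C[C@H]1CN(C(=O)OC(C)(C)C)[C@H](CN1C(=O)OC(C)(C)C)C2
F8 | step 15 | N-(2,6-diamino-4-oxo-3,4-dihydropyrimidin-5-yl) amide of acid F7 | Nc1nc(N)c(NC(=O)c2cc3cc(c2O)Oc2ccc(cc2)C[C@H]2CN(C(=O)OC(C)(C)C)[C@H](CN2C(=O)OC(C)(C)C)C3)c(=O)[nH]1
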